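**Retrosynthetic overview**

1. Target 17 is the hydrogen malonate of (13E)-labda-7,13-dien-15-ol 15. The C15–O acyl bond is cut last, giving alcohol 15 and Meldrum's acid 16.
2. The strategy rests on the E-trisubstituted C13=C14 alkene (C16 methyl on C13, oxygenated C15 on C14) on the C11–C12 tether of the trans-decalin (rings A and B; C5, C9, C10). It is read as a methyl/hydroxymethyl syn-adduct of terminal alkyne 10, with C13–C16 from AlMe3 11 and C14–C15 from formaldehyde 12.
3. Alkyne 10 comes from the C13 methyl ketone by enol phosphate elimination, and its C7=C8 alkene from E1 dehydration of the 8α-ol. The 8α-OH is masked as a TMS ether during alkyne formation so that the acid-mediated dehydration can be run with no ketone present.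
4. Ketone 4 comes from sclareol 1 by cleaving C13–C14 and C14–C15 of the vinyl carbinol. No ring is formed in the route; rings A and B with C5, C9 and C10 are carried over unchanged from 1.

Key step: step 5

Remark on numbering: labdane numbering is used throughout. The terminal alkyne carbon of 10 is the former C16 methyl carbon of ketone 4 and becomes C14 of the target; the methyl from AlMe3 becomes C16 and the formaldehyde carbon becomes C15.

**Route**

Step 1
Reactants: 1 sclareol ((13R)-labd-14-ene-8α,13-diol)
Product: 4 8α-hydroxy-14,15-dinorlabdan-13-one, via labdane-8α,13,14,15-tetraol 2 (not isolated), via 8α,13-dihydroxy-15-norlabdan-14-al 3 (not isolated)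
Conditions: OsO4 (2 mol%), NaIO4 (4 equiv), 2,6-lutidine (2 equiv), 1,4-dioxane/H2O (3:1), 20 °C
Reagents that add atoms: none
Why: Lemieux–Johnson oxidation: OsO4 dihydroxylates the only alkene (the monosubstituted vinyl group), periodate cleaves the glycol (C14–C15) and then the α-hydroxy aldehyde (C13–C14), so that C13 should emerge as the methyl ketone carrying the original C13 oxygen, while lutidine keeps the medium near neutral and C5, C8, C9 and C10 are untouched.

Step 2
Reactants: 4 8α-hydroxy-14,15-dinorlabdan-13-one
Product: 5 8α-(trimethylsilyloxy)-14,15-dinorlabdan-13-one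
Conditions: 1-(trimethylsilyl)imidazole (2 equiv), CH2Cl2, 20 → 40 °C
Reagents that add atoms: 1-(trimethylsilyl)imidazole, C[Si](C)(C)n1ccnc1
Why: O-silylation by silyl transfer from the N-silylimidazole should cap the hindered tertiary alcohol without enolising the ketone, removing the acidic OH that would consume base and add to the C13 carbonyl in step 3.

Step 3
Reactants: 5 8α-(trimethylsilyloxy)-14,15-dinorlabdan-13-one
Product: 8 8α-(trimethylsilyloxy)-14,15-dinorlabd-13(16)-yne, via lithium enolate 6 (not isolated), via enol phosphate 7 (not isolated)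
Conditions: LiN(iPr)2 (1.1 equiv), THF, −78 °C; ClP(O)(OEt)2 (1.15 equiv), −78 → 20 °C; then LiN(iPr)2 (2.3 equiv), THF, −78 → 20 °C; aq NH4Cl
Reagents that add atoms: none
Why: Methyl ketone to terminal alkyne by the enol phosphate route: kinetic deprotonation at the methyl group, O-phosphorylation, and base-induced β-elimination of diethyl phosphate from the 1-alken-2-yl phosphate, with the excess base taken up by the acidic alkyne C–H; partial loss of the TMS group on work-up would be harmless because step 4 removes it.

Step 4
Reactants: 8 8α-(trimethylsilyloxy)-14,15-dinorlabd-13(16)-yne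
Product: 10 14,15-dinorlabd-7-en-13(16)-yne, via 8α-hydroxy-14,15-dinorlabd-13(16)-yne 9 (not isolated)
Conditions: conc. H2SO4 (1.5 equiv), EtOH, 20 °C, quenched with aq NaHCO3 as soon as 9 is consumed
Reagents that add atoms: none
Why: Acidic ethanolysis of the TMS ether followed by E1 dehydration: the tertiary C8 cation should lose an axial C7 proton faster than the hindered C9 methine proton or a C17 methyl proton, giving the trisubstituted C7=C8 alkene under kinetic control (as in related 8α-hydroxy drimanes), while the terminal alkyne is inert to protic acid without a metal catalyst and C9 keeps its configuration.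

Step 5
Reactants: 10 14,15-dinorlabd-7-en-13(16)-yne; 11 trimethylaluminium; 12 formaldehyde (used as paraformaldehyde)
Product: 15 (13E)-labda-7,13-dien-15-ol, via alkenyldimethylalane 13 (not isolated), via lithium alkenylalanate 14 (not isolated)
Conditions: AlMe3 (2.0 equiv), Cp2ZrCl2 (0.25 equiv), CH2Cl2, 20 °C; volatiles removed in vacuo; n-BuLi (1.0 equiv), hexane/THF, −78 → 0 °C; (CH2O)n (3 equiv), THF, 20 °C; 1 M HCl, 0 °C
Reagents that add atoms: trimethylaluminium, C[Al](C)C; formaldehyde (from paraformaldehyde), C=O
Why: Zirconium-catalysed carboalumination (Negishi methylalumination) with alanate hydroxymethylation: a methylzirconium–aluminium species adds methyl and metal syn across the terminal alkyne of 10, methyl to the internal carbon C13 (forming C13–C16) and metal to the terminal carbon, and transmetalation leaves alkenyldimethylalane 13. n-BuLi turns 13 into the more nucleophilic alanate 14, whose alkenyl–aluminium bond adds to formaldehyde with retention of geometry, forming C14–C15 and, after acidic work-up, allylic alcohol 15. The closest known reaction type is this same one-flask conversion of terpenoid terminal alkynes into (E)-3-methylalk-2-en-1-ols. No ring is closed and no stereocentre is created; the only stereochemical element set is the C13=C14 geometry, fixed as E by syn addition and retentive trapping. The step needs methyl delivery to C13 and reaction at the alkyne only: the unhindered monosubstituted alkyne on a plain CH2CH2 tether should secure the first, and the trisubstituted ring alkene C7=C8 should not insert under these conditions. C5, C9 and C10 are remote from the reacting site and untouched.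

Step 6
Reactants: 15 (13E)-labda-7,13-dien-15-ol; 16 Meldrum's acid (2,2-dimethyl-1,3-dioxane-4,6-dione)
Product: 17 (13E)-labda-7,13-dien-15-yl hydrogen malonate
Conditions: Meldrum's acid (1.1 equiv), toluene, 90 °C
Reagents that add atoms: Meldrum's acid, CC1(C)OC(=O)CC(=O)O1
Why: Ring-opening acylation of Meldrum's acid by the primary allylic alcohol with loss of acetone should give the malonic half-ester directly; only one acyl transfer is possible, so no diester can form, and the temperature stays below that at which the half-ester decarboxylates.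

**Compound list**

1 | sclareol, (13R)-labd-14-ene-8α,13-diol | C[C@@]1(O)CC[C@H]2C(C)(C)CCC[C@]2(C)[C@H]1CC[C@@](C)(O)C=C | starting material
2 | labdane-8α,13,14,15-tetraol (C13 as in 1, C14 epimer mixture) | C[C@@]1(O)CC[C@H]2C(C)(C)CCC[C@]2(C)[C@H]1CC[C@@](C)(O)C(O)CO | intermediate (not isolated)
3 | 8α,13-dihydroxy-15-norlabdan-14-al | C[C@@]1(O)CC[C@H]2C(C)(C)CCC[C@]2(C)[C@H]1CC[C@@](C)(O)C=O | intermediate (not isolated)
4 | 8α-hydroxy-14,15-dinorlabdan-13-one | C[C@@]1(O)CC[C@H]2C(C)(C)CCC[C@]2(C)[C@H]1CCC(C)=O | intermediate
5 | 8α-(trimethylsilyloxy)-14,15-dinorlabdan-13-one | C[C@@]1(O[Si](C)(C)C)CC[C@H]2C(C)(C)CCC[C@]2(C)[C@H]1CCC(C)=O | intermediate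
6 | lithium 8α-(trimethylsilyloxy)-14,15-dinorlabd-13(16)-en-13-olate (kinetic enolate of 5) | C[C@@]1(O[Si](C)(C)C)CC[C@H]2C(C)(C)CCC[C@]2(C)[C@H]1CCC(=C)[O-].[Li+] | intermediate (not isolated)
7 | diethyl 8α-(trimethylsilyloxy)-14,15-dinorlabd-13(16)-en-13-yl phosphate | C[C@@]1(O[Si](C)(C)C)CC[C@H]2C(C)(C)CCC[C@]2(C)[C@H]1CCC(=C)OP(=O)(OCC)OCC | intermediate (not isolated)
8 | 8α-(trimethylsilyloxy)-14,15-dinorlabd-13(16)-yne (side chain CH2CH2C≡CH) | C[C@@]1(O[Si](C)(C)C)CC[C@H]2C(C)(C)CCC[C@]2(C)[C@H]1CCC#C | intermediate
9 | 8α-hydroxy-14,15-dinorlabd-13(16)-yne | C[C@@]1(O)CC[C@H]2C(C)(C)CCC[C@]2(C)[C@H]1CCC#C | intermediate (not isolated)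
10 | (5S,9S,10S)-14,15-dinorlabd-7-en-13(16)-yne | CC1=CC[C@H]2C(C)(C)CCC[C@]2(C)[C@H]1CCC#C | intermediate (key-step precursor)
11 | trimethylaluminium | C[Al](C)C | starting material
12 | formaldehyde (as paraformaldehyde) | C=O | starting material
13 | dimethyl[(13E)-15-norlabda-7,13-dien-14-yl]alane | CC1=CC[C@H]2C(C)(C)CCC[C@]2(C)[C@H]1CC/C(C)=C/[Al](C)C | intermediate (not isolated)
14 | lithium butyl(dimethyl)[(13E)-15-norlabda-7,13-dien-14-yl]alanate | CC1=CC[C@H]2C(C)(C)CCC[C@]2(C)[C@H]1CC/C(C)=C/[Al-](C)(C)CCCC.[Li+] | intermediate (not isolated)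
15 | (5S,9S,10S,13E)-labda-7,13-dien-15-ol | CC1=CC[C@H]2C(C)(C)CCC[C@]2(C)[C@H]1CC/C(C)=C/CO | intermediate (key-step product)
16 | Meldrum's acid | CC1(C)OC(=O)CC(=O)O1 | starting material
17 | (5S,9S,10S,13E)-labda-7,13-dien-15-yl hydrogen malonate | CC1=CC[C@H]2C(C)(C)CCC[C@]2(C)[C@H]1CC/C(C)=C/COC(=O)CC(=O)O | target

**Step count**

Total steps: 6. Longest linear sequence: 6 steps (1 → 4 → 5 → 8 → 10 → 15 → 17).

**Steps most likely to fail**

1. Step 4. Proton loss from the C8 cation may be poorly regioselective (toward C17 or C9), and prolonged acid contact may re-protonate the alkene and move it to the tetrasubstituted C8=C9 position or trigger hydride and methyl shifts. Minor ring B alkene isomers could be removed on AgNO3-impregnated silica at the stage of 15 at the latest. Fallback, setting out from 4 and returning at 10: the dehydration is moved to the ketone stage and run without acid. Ketone 4 is treated with the Burgess reagent (methyl N-(triethylammoniosulfonyl)carbamate, benzene, 50 °C), which forms the sulfamate ester 8α-[(methoxycarbonyl)sulfamoyloxy]-14,15-dinorlabdan-13-one F1 and eliminates it thermally in a syn fashion. The ring B alkene regioisomers are separated on AgNO3-impregnated silica to give 14,15-dinorlabd-7-en-13-one F2. F2 is then taken through the LiN(iPr)2 / ClP(O)(OEt)2 / LiN(iPr)2 sequence of step 3, via its lithium enolate F3 and the enol phosphate diethyl 14,15-dinorlabda-7,13(16)-dien-13-yl phosphate F4, to alkyne 10.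

2. Step 5. Transfer of the alkenyl group from the alanate to poorly soluble paraformaldehyde may be incomplete, so that protodemetalation on work-up competes; a minor share of carbometalation with the reverse regiochemistry is also possible. Fallback, setting out from 10 and returning at 15: alkenylalane 13 is generated as in step 5 and trapped directly, without ate-complex formation, with ethyl chloroformate (ClCO2Et, CH2Cl2, 20 °C). This should give ethyl (13E)-labda-7,13-dien-15-oate F5 with retention of geometry. F5 is reduced with i-Bu2AlH (CH2Cl2, −78 °C) to alcohol 15.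

3. Step 1. Hydroxy ketone 4 may close onto its 8α-OH to a cyclic enol ether that the osmium/periodate couple cleaves further (over-oxidation), or the second periodate cleavage may stall. Fallback, setting out from 1 and returning at 4: the vinyl group is ozonised (O3, CH2Cl2, −78 °C) to the ozonide 3-[(13R)-8α,13-dihydroxy-14,15-dinorlabdan-13-yl]-1,2,4-trioxolane F6. F6 is reduced in the same flask with NaBH4 (MeOH, −78 → 20 °C) to 15-norlabdane-8α,13,14-triol F7. The 13,14-glycol of F7 is then cleaved with NaIO4 (THF/H2O, 20 °C) in an osmium-free medium to ketone 4.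

**Further compounds**

F1 | step 4 | 8α-[(methoxycarbonyl)sulfamoyloxy]-14,15-dinorlabdan-13-one | C[C@@]1(OS(=O)(=O)NC(=O)OC)CC[C@H]2C(C)(C)CCC[C@]2(C)[C@H]1CCC(C)=O
F2 | step 4 | 14,15-dinorlabd-7-en-13-one | CC1=CC[C@H]2C(C)(C)CCC[C@]2(C)[C@H]1CCC(C)=O
F3 | step 4 | lithium 14,15-dinorlabda-7,13(16)-dien-13-olate | CC1=CC[C@H]2C(C)(C)CCC[C@]2(C)[C@H]1CCC(=C)[O-].[Li+]
F4 | step 4 | diethyl 14,15-dinorlabda-7,13(16)-dien-13-yl phosphate | CC1=CC[C@H]2C(C)(C)CCC[C@]2(C)[C@H]1CCC(=C)OP(=O)(OCC)OCC
F5 | step 5 | ethyl (13E)-labda-7,13-dien-15-oate | CC1=CC[C@H]2C(C)(C)CCC[C@]2(C)[C@H]1CC/C(C)=C/C(=O)OCC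
F6 | step 1 | 3-[(13R)-8α,13-dihydroxy-14,15-dinorlabdan-13-yl]-1,2,4-trioxolane (ozonide of 1) | C[C@@]1(O)CC[C@H]2C(C)(C)CCC[C@]2(C)[C@H]1CC[C@@](C)(O)C3OOCO3
F7 | step 1 | 15-norlabdane-8α,13,14-triol | C[C@@]1(O)CC[C@H]2C(C)(C)CCC[C@]2(C)[C@H]1CC[C@@](C)(O)CO
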